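**Retrosynthetic overview**
1. Target ⇐ late oxidation of the C14 allylic alcohol, esterification of C8–OH with (S)-2-methylbutanoic acid and acetylation of C15–OH on a tris-silylated 12,6-olide.
2. Ten-membered carbocycle and α-methylene γ-lactone ⇐ one flask: a new iridium-catalysed macrocyclising 2-(alkoxycarbonyl)allylation forms C6–C7 (sets C6 and C7) from an acyclic C6 allylic alcohol carrying a C7 Morita–Baylis–Hillman carbonate; the carbocycle closes first, the lactone second.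
3. Acrylate unit ⇐ C7 aldehyde + methyl propiolate; C8–C10/C14 ⇐ reductive opening of an (E)-α-alkylidene γ-butyrolactone (a temporary ring, formed first and opened again).
4. Alkylidene lactone ⇐ Horner–Wadsworth–Emmons union (C1=C10) of a C1 aldehyde with a phosphono lactone made from (S)-PMB glycidyl ether (source of C8).
5. C1–C6/C15 aldehyde ⇐ Negishi coupling of a (Z)-iodoalkene (C4=C5 geometry from trans-hydroalumination/iodination of a but-2-yne-1,4-diol ether) with a zinc homoenolate.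

Abbreviations: TBS = tert-butyldimethylsilyl, TES = triethylsilyl, TBDPS = tert-butyldiphenylsilyl, PMB = 4-methoxybenzyl, Boc = tert-butoxycarbonyl; "TBSO-methyl" means CH2OTBS, and so on. Locants C1 to C15 in the explanations are those of the germacrane skeleton of the target (C12 lactone carbonyl, C13 exocyclic methylene, C14 aldehyde carbon, C15 acetoxymethyl carbon).

Assumption: SEGPHOS is taken as whichever antipode directs the allyl group to the Si face of the C6 aldehyde; (S)-PMB glycidyl ether and BrZnCH2CH2CO2Et (0.5 M in THF) are bought.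

**Route**

Step 1
Reactants: 1 but-2-yne-1,4-diol
Product: 2 4-(TBSO)but-2-yn-1-ol
Conditions: TBSCl (0.33 equiv), imidazole, DMF, 0 °C to rt (diol in threefold excess)
Reagents that add atoms: tert-butyldimethylsilyl chloride, CC(C)(C)[Si](C)(C)Cl
Why: Silylation of a symmetrical diol used in excess gives the mono-ether in high yield based on the silyl chloride (silyl ether formation).

Step 2
Reactants: 2 4-(TBSO)but-2-yn-1-ol
Product: 4 (Z)-4-(TBSO)-3-iodobut-2-en-1-ol, via alkenylalanate 3 (not isolated)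
Conditions: NaAlH2(OCH2CH2OMe)2 (Red-Al, 1.5 equiv), THF, 0 °C; then N-iodosuccinimide, −78 to 0 °C
Reagents that add atoms: N-iodosuccinimide, O=C1CCC(=O)N1I
Why: Alkoxide-directed trans-hydroalumination puts aluminium on the distal alkyne carbon and iododealumination with retention gives the (Z)-iodoalkene, which fixes the C4=C5 geometry with C15 trans to C6.

Step 3
Reactants: 4 (Z)-4-(TBSO)-3-iodobut-2-en-1-ol
Product: 5 (Z)-1-(TBSO)-2-iodo-4-(TESO)but-2-ene
Conditions: TESCl, imidazole, CH2Cl2, 0 °C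
Reagents that add atoms: chlorotriethylsilane, CC[Si](CC)(CC)Cl
Why: Routine silylation of the primary allylic alcohol; the labile TES group lets C6–OH be freed later beside TBS and TBDPS ethers.

Step 4
Reactants: 5 (Z)-1-(TBSO)-2-iodo-4-(TESO)but-2-ene, 6 (3-ethoxy-3-oxopropyl)zinc bromide (BrZnCH2CH2CO2Et)
Product: 7 ethyl (E)-4-(TBSO-methyl)-6-(TESO)hex-4-enoate
Conditions: Pd(PPh3)4 (5 mol %), THF, 50 °C
Reagents that add atoms: none
Why: Negishi coupling of an alkenyl iodide with an ester-bearing alkylzinc on zerovalent palladium proceeds with retention of alkene geometry, so C3 ends up cis to C6.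

Step 5
Reactants: 7 ethyl (E)-4-(TBSO-methyl)-6-(TESO)hex-4-enoate
Product: 8 (E)-4-(TBSO-methyl)-6-(TESO)hex-4-enal
Conditions: i-Bu2AlH (1.1 equiv), CH2Cl2, −78 °C
Reagents that add atoms: none
Why: Low-temperature i-Bu2AlH reduction stops at the aluminium hemiacetal and releases the aldehyde on work-up (partial ester reduction).

Step 6
Reactants: 9 (S)-2-(PMBO-methyl)oxirane, 10 triethyl phosphonoacetate
Product: 11 diethyl [(5S)-2-oxo-5-(PMBO-methyl)oxolan-3-yl]phosphonate (both C3 epimers)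
Conditions: NaH, toluene, 0 to 100 °C
Reagents that add atoms: none
Why: The phosphonoacetate anion opens the epoxide at the terminal carbon and the resulting alkoxide lactonises onto the ethyl ester, so the C8 stereocentre comes unchanged from the chiral pool (epoxide opening/lactonisation).

Step 7
Reactants: 8 (E)-4-(TBSO-methyl)-6-(TESO)hex-4-enal, 11 diethyl [(5S)-2-oxo-5-(PMBO-methyl)oxolan-3-yl]phosphonate
Product: 12 (3E,5S)-3-[(E)-4-(TBSO-methyl)-6-(TESO)hex-4-en-1-ylidene]-5-(PMBO-methyl)oxolan-2-one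
Conditions: t-BuOK, THF, 0 °C to rt
Reagents that add atoms: none
Why: Horner–Wadsworth–Emmons olefination of the lactone phosphonate gives mainly the (E)-alkylidene lactone (chain anti to the carbonyl), which sets the C1=C10 geometry with C2 cis to C9; the minor Z isomer is removed by chromatography.

Step 8
Reactants: 12 (3E,5S)-3-[(E)-4-(TBSO-methyl)-6-(TESO)hex-4-en-1-ylidene]-5-(PMBO-methyl)oxolan-2-one
Product: 13 (2S,4E,8E)-4-(hydroxymethyl)-1-(PMBO)-8-(TBSO-methyl)-10-(TESO)deca-4,8-dien-2-ol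
Conditions: i-Bu2AlH (4 equiv), CH2Cl2, −78 to 0 °C
Reagents that add atoms: none
Why: i-Bu2AlH reduces the unsaturated lactone by 1,2-addition to the allylic 1,4-diol without touching alkene geometry or the C8 centre.

Step 9
Reactants: 13 (2S,4E,8E)-4-(hydroxymethyl)-1-(PMBO)-8-(TBSO-methyl)-10-(TESO)deca-4,8-dien-2-ol
Product: 14 (2S,4E,8E)-1-(PMBO)-8-(TBSO-methyl)-4-(TBDPSO-methyl)-10-(TESO)deca-4,8-dien-2-ol
Conditions: TBDPSCl (1.05 equiv), imidazole, CH2Cl2, −20 °C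
Reagents that add atoms: tert-butyldiphenylsilyl chloride, CC(C)(C)[Si](Cl)(c1ccccc1)c1ccccc1
Why: The bulky silyl chloride reacts with the primary allylic C14–OH much faster than with the secondary C8–OH (selective silylation).

Step 10
Reactants: 14 (2S,4E,8E)-1-(PMBO)-8-(TBSO-methyl)-4-(TBDPSO-methyl)-10-(TESO)deca-4,8-dien-2-ol
Product: 15 (2S,4E,8E)-1-(PMBO)-2-(TBSO)-8-(TBSO-methyl)-4-(TBDPSO-methyl)-10-(TESO)deca-4,8-diene
Conditions: TBSOTf, 2,6-lutidine, CH2Cl2, −78 °C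
Reagents that add atoms: tert-butyldimethylsilyl trifluoromethanesulfonate, CC(C)(C)[Si](C)(C)OS(=O)(=O)C(F)(F)F
Why: A silyl triflate with a hindered base silylates the remaining secondary C8–OH cleanly.

Step 11
Reactants: 15 (2S,4E,8E)-1-(PMBO)-2-(TBSO)-8-(TBSO-methyl)-4-(TBDPSO-methyl)-10-(TESO)deca-4,8-diene
Product: 16 (2S,4E,8E)-2-(TBSO)-8-(TBSO-methyl)-4-(TBDPSO-methyl)-10-(TESO)deca-4,8-dien-1-ol
Conditions: DDQ, CH2Cl2/pH 7 buffer (10:1), 0 °C
Reagents that add atoms: none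
Why: DDQ oxidises the electron-rich PMB ether to an oxocarbenium ion that is hydrolysed, while the silyl ethers stay intact under buffered conditions (oxidative PMB cleavage).

Step 12
Reactants: 16 (2S,4E,8E)-2-(TBSO)-8-(TBSO-methyl)-4-(TBDPSO-methyl)-10-(TESO)deca-4,8-dien-1-ol
Product: 17 (2S,4E,8E)-2-(TBSO)-8-(TBSO-methyl)-4-(TBDPSO-methyl)-10-(TESO)deca-4,8-dienal
Conditions: Dess–Martin periodinane, pyridine, CH2Cl2, 0 °C to rt
Reagents that add atoms: none
Why: Buffered Dess–Martin oxidation gives the α-silyloxy aldehyde (C7) without epimerising C8.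

Step 13
Reactants: 17 (2S,4E,8E)-2-(TBSO)-8-(TBSO-methyl)-4-(TBDPSO-methyl)-10-(TESO)deca-4,8-dienal, 18 methyl propiolate
Product: 20 methyl (4S,6E,10E)-3-hydroxy-2-methylidene-4-(TBSO)-10-(TBSO-methyl)-6-(TBDPSO-methyl)-12-(TESO)dodeca-6,10-dienoate (both C3 epimers), via vinylalane 19 (not isolated)
Conditions: i-Bu2AlH, N-methylmorpholine N-oxide, THF, 0 °C, methyl propiolate; then 17, 0 °C to rt
Reagents that add atoms: none
Why: Hydroalumination of the propiolate gives an α-aluminoacrylate that adds to the aldehyde and forms the C7–C11 bond under non-basic conditions (vinylalumination, a Morita–Baylis–Hillman surrogate); the new C7 carbinol centre is irrelevant because it later becomes an allyl terminus.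

Step 14
Reactants: 20 methyl (4S,6E,10E)-3-hydroxy-2-methylidene-4-(TBSO)-10-(TBSO-methyl)-6-(TBDPSO-methyl)-12-(TESO)dodeca-6,10-dienoate
Product: 21 methyl (4S,6E,10E)-3-(BocO)-2-methylidene-4-(TBSO)-10-(TBSO-methyl)-6-(TBDPSO-methyl)-12-(TESO)dodeca-6,10-dienoate
Conditions: Boc2O, DMAP (10 mol %), CH2Cl2, 0 °C
Reagents that add atoms: di-tert-butyl dicarbonate, CC(C)(C)OC(=O)OC(=O)OC(C)(C)C
Why: DMAP-catalysed acylation turns the allylic alcohol into an ionisable tert-butyl carbonate (carbonate formation).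

Step 15
Reactants: 21 methyl (4S,6E,10E)-3-(BocO)-2-methylidene-4-(TBSO)-10-(TBSO-methyl)-6-(TBDPSO-methyl)-12-(TESO)dodeca-6,10-dienoate
Product: 22 methyl (4S,6E,10E)-3-(BocO)-12-hydroxy-2-methylidene-4-(TBSO)-10-(TBSO-methyl)-6-(TBDPSO-methyl)dodeca-6,10-dienoate
Conditions: PPTS (10 mol %), MeOH/CH2Cl2 (1:1), 0 °C
Reagents that add atoms: none
Why: Mild acid methanolysis cleaves the primary TES ether much faster than the TBS ethers, the TBDPS ether or the carbonate (selective desilylation).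

Step 16
Reactants: 22 methyl (4S,6E,10E)-3-(BocO)-12-hydroxy-2-methylidene-4-(TBSO)-10-(TBSO-methyl)-6-(TBDPSO-methyl)dodeca-6,10-dienoate
Product: 25 (3aS,4S,6E,10E,11aR)-3-methylidene-4-(TBSO)-10-(TBSO-methyl)-6-(TBDPSO-methyl)-3a,4,5,8,9,11a-hexahydrocyclodeca[b]furan-2(3H)-one, via enal carbonate 23 (not isolated), via hydroxy ester 24 (not isolated)
Conditions: [Ir(cod)Cl]2 (10 mol %), SEGPHOS (20 mol %, antipode giving 25), 4-cyano-3-nitrobenzoic acid (20 mol %), Cs2CO3 (40 mol %), THF, 80 °C, syringe-pump addition of 22 over 12 h (final 2 mM)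
Reagents that add atoms: none
Why: Proposed new method: a redox-neutral, macrocyclising iridium-catalysed transfer-hydrogenative 2-(alkoxycarbonyl)allylation, in which the cyclometalated trivalent iridium C,O-benzoate dehydrogenates the C6 allylic alcohol to enal 23, the resulting monovalent iridium ionises the carbonate (loss of CO2 and tert-butoxide, both C7 epimers converging on one allyl complex), and the primary σ-allyl form (Ir on C13, C8-bearing substituent pseudo-equatorial) adds through a closed chair transition state to the Si face of the enal under ligand control to give the anti adduct 24 (6,7-trans), which lactonises in the flask; the ring and C6/C7 are thus set by catalyst and chair geometry while C8 is preset, and the closest known chemistry is the intermolecular iridium-catalysed 2-(alkoxycarbonyl)allylation and anti-crotylation of primary alcohols, not yet shown for γ-substituted donors, intramolecularly, or for ten-membered carbocycles.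

Step 17
Reactants: 25 (3aS,4S,6E,10E,11aR)-3-methylidene-4-(TBSO)-10-(TBSO-methyl)-6-(TBDPSO-methyl)-3a,4,5,8,9,11a-hexahydrocyclodeca[b]furan-2(3H)-one
Product: 26 (3aR,4S,6E,10E,11aR)-4-hydroxy-10-(hydroxymethyl)-3-methylidene-6-(TBDPSO-methyl)-3a,4,5,8,9,11a-hexahydrocyclodeca[b]furan-2(3H)-one
Conditions: 48% aq. HF/MeCN (1:19), 0 °C to rt
Reagents that add atoms: none
Why: Aqueous HF cleaves the primary and the secondary TBS ether far faster than the TBDPS ether, freeing C15–OH and C8–OH (selective desilylation).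

Step 18
Reactants: 26 (3aR,4S,6E,10E,11aR)-4-hydroxy-10-(hydroxymethyl)-3-methylidene-6-(TBDPSO-methyl)-3a,4,5,8,9,11a-hexahydrocyclodeca[b]furan-2(3H)-one
Product: 27 [(3aR,4S,6E,10E,11aR)-4-hydroxy-3-methylidene-2-oxo-6-(TBDPSO-methyl)-2,3,3a,4,5,8,9,11a-octahydrocyclodeca[b]furan-10-yl]methyl acetate
Conditions: AcCl (1.1 equiv), 2,4,6-collidine, CH2Cl2, −78 °C
Reagents that add atoms: acetyl chloride, CC(Cl)=O
Why: At −78 °C with a hindered base the primary allylic C15–OH is acetylated much faster than the hindered secondary C8–OH (selective acylation).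

Step 19
Reactants: 27 [(3aR,4S,6E,10E,11aR)-4-hydroxy-3-methylidene-2-oxo-6-(TBDPSO-methyl)-2,3,3a,4,5,8,9,11a-octahydrocyclodeca[b]furan-10-yl]methyl acetate, 28 (S)-2-methylbutanoic acid
Product: 29 (3aR,4S,6E,10E,11aR)-10-(acetoxymethyl)-3-methylidene-2-oxo-6-(TBDPSO-methyl)-2,3,3a,4,5,8,9,11a-octahydrocyclodeca[b]furan-4-yl (2S)-2-methylbutanoate
Conditions: DCC, DMAP (20 mol %), CH2Cl2, 0 °C to rt
Reagents that add atoms: none
Why: Steglich esterification acylates C8–OH with retention at C8 and, under these mild conditions, without racemising the α-stereocentre of the acid.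

Step 20
Reactants: 29 (3aR,4S,6E,10E,11aR)-10-(acetoxymethyl)-3-methylidene-2-oxo-6-(TBDPSO-methyl)-2,3,3a,4,5,8,9,11a-octahydrocyclodeca[b]furan-4-yl (2S)-2-methylbutanoate
Product: 30 (3aR,4S,6E,10E,11aR)-10-(acetoxymethyl)-6-(hydroxymethyl)-3-methylidene-2-oxo-2,3,3a,4,5,8,9,11a-octahydrocyclodeca[b]furan-4-yl (2S)-2-methylbutanoate
Conditions: HF·pyridine, pyridine/THF, 0 °C to rt
Reagents that add atoms: none
Why: Buffered fluoride cleaves the TBDPS ether while the two esters and the methylene lactone survive (desilylation).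

Step 21
Reactants: 30 (3aR,4S,6E,10E,11aR)-10-(acetoxymethyl)-6-(hydroxymethyl)-3-methylidene-2-oxo-2,3,3a,4,5,8,9,11a-octahydrocyclodeca[b]furan-4-yl (2S)-2-methylbutanoate
Product: 31 (3aR,4S,6E,10E,11aR)-10-(acetoxymethyl)-6-formyl-3-methylidene-2-oxo-2,3,3a,4,5,8,9,11a-octahydrocyclodeca[b]furan-4-yl (2S)-2-methylbutanoate (CNP0230988.8)
Conditions: MnO2 (20 equiv), CH2Cl2, rt
Reagents that add atoms: none
Why: MnO2 oxidises only the primary allylic alcohol to the conjugated aldehyde and leaves esters, alkene geometry and the methylene lactone untouched (allylic oxidation).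

**Compound list**
1 | but-2-yne-1,4-diol | OCC#CCO | starting material
2 | 4-(TBSO)but-2-yn-1-ol | OCC#CCO[Si](C)(C)C(C)(C)C | intermediate
3 | sodium 3-(TBSO-methyl)-2,2-bis(2-methoxyethoxy)-2,5-dihydro-1,2-oxaaluminol-2-uide (cyclic alkenylalanate) | [Na+].COCCO[Al-]1(OCCOC)OCC=C1CO[Si](C)(C)C(C)(C)C | intermediate
4 | (Z)-4-(TBSO)-3-iodobut-2-en-1-ol | OC/C=C(\I)CO[Si](C)(C)C(C)(C)C | intermediate
5 | (Z)-1-(TBSO)-2-iodo-4-(TESO)but-2-ene | CC[Si](CC)(CC)OC/C=C(\I)CO[Si](C)(C)C(C)(C)C | intermediate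
6 | (3-ethoxy-3-oxopropyl)zinc bromide (BrZnCH2CH2CO2Et) | CCOC(=O)CC[Zn]Br | starting material
7 | ethyl (E)-4-(TBSO-methyl)-6-(TESO)hex-4-enoate | CC[Si](CC)(CC)OC/C=C(/CO[Si](C)(C)C(C)(C)C)CCC(=O)OCC | intermediate
8 | (E)-4-(TBSO-methyl)-6-(TESO)hex-4-enal | CC[Si](CC)(CC)OC/C=C(/CO[Si](C)(C)C(C)(C)C)CCC=O | intermediate
9 | (S)-2-(PMBO-methyl)oxirane | COc1ccc(COC[C@@H]2CO2)cc1 | starting material
10 | triethyl phosphonoacetate | CCOC(=O)CP(=O)(OCC)OCC | starting material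
11 | diethyl [(5S)-2-oxo-5-(PMBO-methyl)oxolan-3-yl]phosphonate (both C3 epimers) | CCOP(=O)(OCC)C1C[C@@H](COCc2ccc(OC)cc2)OC1=O | intermediate
12 | (3E,5S)-3-[(E)-4-(TBSO-methyl)-6-(TESO)hex-4-en-1-ylidene]-5-(PMBO-methyl)oxolan-2-one | CC[Si](CC)(CC)OC/C=C(/CO[Si](C)(C)C(C)(C)C)CC/C=C1\C[C@@H](COCc2ccc(OC)cc2)OC1=O | intermediate
13 | (2S,4E,8E)-4-(hydroxymethyl)-1-(PMBO)-8-(TBSO-methyl)-10-(TESO)deca-4,8-dien-2-ol | CC[Si](CC)(CC)OC/C=C(/CO[Si](C)(C)C(C)(C)C)CC/C=C(/CO)C[C@H](O)COCc1ccc(OC)cc1 | intermediate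
14 | (2S,4E,8E)-1-(PMBO)-8-(TBSO-methyl)-4-(TBDPSO-methyl)-10-(TESO)deca-4,8-dien-2-ol | CC[Si](CC)(CC)OC/C=C(/CO[Si](C)(C)C(C)(C)C)CC/C=C(/CO[Si](c1ccccc1)(c1ccccc1)C(C)(C)C)C[C@H](O)COCc1ccc(OC)cc1 | intermediate
15 | (2S,4E,8E)-1-(PMBO)-2-(TBSO)-8-(TBSO-methyl)-4-(TBDPSO-methyl)-10-(TESO)deca-4,8-diene | CC[Si](CC)(CC)OC/C=C(/CO[Si](C)(C)C(C)(C)C)CC/C=C(/CO[Si](c1ccccc1)(c1ccccc1)C(C)(C)C)C[C@H](O[Si](C)(C)C(C)(C)C)COCc1ccc(OC)cc1 | intermediate
16 | (2S,4E,8E)-2-(TBSO)-8-(TBSO-methyl)-4-(TBDPSO-methyl)-10-(TESO)deca-4,8-dien-1-ol | CC[Si](CC)(CC)OC/C=C(/CO[Si](C)(C)C(C)(C)C)CC/C=C(/CO[Si](c1ccccc1)(c1ccccc1)C(C)(C)C)C[C@H](O[Si](C)(C)C(C)(C)C)CO | intermediate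
17 | (2S,4E,8E)-2-(TBSO)-8-(TBSO-methyl)-4-(TBDPSO-methyl)-10-(TESO)deca-4,8-dienal | CC[Si](CC)(CC)OC/C=C(/CO[Si](C)(C)C(C)(C)C)CC/C=C(/CO[Si](c1ccccc1)(c1ccccc1)C(C)(C)C)C[C@H](O[Si](C)(C)C(C)(C)C)C=O | intermediate
18 | methyl propiolate | C#CC(=O)OC | starting material
19 | methyl 2-(diisobutylalumanyl)prop-2-enoate | C=C(C(=O)OC)[Al](CC(C)C)CC(C)C | intermediate
20 | methyl (4S,6E,10E)-3-hydroxy-2-methylidene-4-(TBSO)-10-(TBSO-methyl)-6-(TBDPSO-methyl)-12-(TESO)dodeca-6,10-dienoate (both C3 epimers) | CC[Si](CC)(CC)OC/C=C(/CO[Si](C)(C)C(C)(C)C)CC/C=C(/CO[Si](c1ccccc1)(c1ccccc1)C(C)(C)C)C[C@H](O[Si](C)(C)C(C)(C)C)C(O)C(=C)C(=O)OC | intermediate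
21 | methyl (4S,6E,10E)-3-(BocO)-2-methylidene-4-(TBSO)-10-(TBSO-methyl)-6-(TBDPSO-methyl)-12-(TESO)dodeca-6,10-dienoate (both C3 epimers) | CC[Si](CC)(CC)OC/C=C(/CO[Si](C)(C)C(C)(C)C)CC/C=C(/CO[Si](c1ccccc1)(c1ccccc1)C(C)(C)C)C[C@H](O[Si](C)(C)C(C)(C)C)C(OC(=O)OC(C)(C)C)C(=C)C(=O)OC | intermediate
22 | methyl (4S,6E,10E)-3-(BocO)-12-hydroxy-2-methylidene-4-(TBSO)-10-(TBSO-methyl)-6-(TBDPSO-methyl)dodeca-6,10-dienoate (both C3 epimers) | OC/C=C(/CO[Si](C)(C)C(C)(C)C)CC/C=C(/CO[Si](c1ccccc1)(c1ccccc1)C(C)(C)C)C[C@H](O[Si](C)(C)C(C)(C)C)C(OC(=O)OC(C)(C)C)C(=C)C(=O)OC | intermediate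
23 | methyl (4S,6E,10E)-3-(BocO)-2-methylidene-12-oxo-4-(TBSO)-10-(TBSO-methyl)-6-(TBDPSO-methyl)dodeca-6,10-dienoate (both C3 epimers) | O=C/C=C(/CO[Si](C)(C)C(C)(C)C)CC/C=C(/CO[Si](c1ccccc1)(c1ccccc1)C(C)(C)C)C[C@H](O[Si](C)(C)C(C)(C)C)C(OC(=O)OC(C)(C)C)C(=C)C(=O)OC | intermediate
24 | methyl 2-[(1S,2R,3E,7E,10S)-2-hydroxy-10-(TBSO)-4-(TBSO-methyl)-8-(TBDPSO-methyl)cyclodeca-3,7-dien-1-yl]prop-2-enoate | C=C(C(=O)OC)[C@H]1[C@H](O)/C=C(/CO[Si](C)(C)C(C)(C)C)CC/C=C(/CO[Si](c2ccccc2)(c2ccccc2)C(C)(C)C)C[C@@H]1O[Si](C)(C)C(C)(C)C | intermediate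
25 | (3aS,4S,6E,10E,11aR)-3-methylidene-4-(TBSO)-10-(TBSO-methyl)-6-(TBDPSO-methyl)-3a,4,5,8,9,11a-hexahydrocyclodeca[b]furan-2(3H)-one | C=C1C(=O)O[C@@H]2/C=C(/CO[Si](C)(C)C(C)(C)C)CC/C=C(/CO[Si](c3ccccc3)(c3ccccc3)C(C)(C)C)C[C@H](O[Si](C)(C)C(C)(C)C)[C@@H]12 | intermediate
26 | (3aR,4S,6E,10E,11aR)-4-hydroxy-10-(hydroxymethyl)-3-methylidene-6-(TBDPSO-methyl)-3a,4,5,8,9,11a-hexahydrocyclodeca[b]furan-2(3H)-one | C=C1C(=O)O[C@@H]2/C=C(/CO)CC/C=C(/CO[Si](c3ccccc3)(c3ccccc3)C(C)(C)C)C[C@H](O)[C@@H]12 | intermediate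
27 | [(3aR,4S,6E,10E,11aR)-4-hydroxy-3-methylidene-2-oxo-6-(TBDPSO-methyl)-2,3,3a,4,5,8,9,11a-octahydrocyclodeca[b]furan-10-yl]methyl acetate | C=C1C(=O)O[C@@H]2/C=C(/COC(C)=O)CC/C=C(/CO[Si](c3ccccc3)(c3ccccc3)C(C)(C)C)C[C@H](O)[C@@H]12 | intermediate
28 | (S)-2-methylbutanoic acid | CC[C@H](C)C(=O)O | starting material
29 | (3aR,4S,6E,10E,11aR)-10-(acetoxymethyl)-3-methylidene-2-oxo-6-(TBDPSO-methyl)-2,3,3a,4,5,8,9,11a-octahydrocyclodeca[b]furan-4-yl (2S)-2-methylbutanoate | C=C1C(=O)O[C@@H]2/C=C(/COC(C)=O)CC/C=C(/CO[Si](c3ccccc3)(c3ccccc3)C(C)(C)C)C[C@H](OC(=O)[C@@H](C)CC)[C@@H]12 | intermediate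
30 | (3aR,4S,6E,10E,11aR)-10-(acetoxymethyl)-6-(hydroxymethyl)-3-methylidene-2-oxo-2,3,3a,4,5,8,9,11a-octahydrocyclodeca[b]furan-4-yl (2S)-2-methylbutanoate | C=C1C(=O)O[C@@H]2/C=C(/COC(C)=O)CC/C=C(/CO)C[C@H](OC(=O)[C@@H](C)CC)[C@@H]12 | intermediate
31 | (3aR,4S,6E,10E,11aR)-10-(acetoxymethyl)-6-formyl-3-methylidene-2-oxo-2,3,3a,4,5,8,9,11a-octahydrocyclodeca[b]furan-4-yl (2S)-2-methylbutanoate (CNP0230988.8) | C=C1C(=O)O[C@@H]2/C=C(/COC(C)=O)CC/C=C(/C=O)C[C@H](OC(=O)[C@@H](C)CC)[C@@H]12 | target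

**Count and risks**

Total step count: 21. Longest linear sequence: 20 steps (steps 1 to 5 and 7 to 21, from but-2-yne-1,4-diol); step 6 is the only side branch.

The three steps most likely to fail:

Step 16 (the proposed new macrocyclisation). Risks are oligomerisation, O-allylation of the C6 alcohol, conjugate reduction by iridium hydride, and a syn or wrong-face addition. The fallback uses known chemistry, sets out from 20 and comes back at 25. Alcohol 20 is treated with N-bromosuccinimide/Me2S (CH2Cl2, 0 °C), which gives with allylic transposition the (Z)-allylic bromide F1. PPTS in MeOH then frees the C6 alcohol to give bromo alcohol F2, and MnO2 oxidises it to bromo enal F3. Slow addition of F3 to excess CrCl2 in THF (1 mM, rt) effects the stoichiometric Barbier-type Nozaki–Hiyama ring closure by divalent chromium. This reaction is established for ten-membered germacranolide rings and, through a chair with the allyl substituent equatorial, normally gives the anti adduct. The product is hydroxy ester 24, which lactonises on brief treatment with PPTS to 25. Facial control at C6 then rests on the C8 stereocentre and the ring, not on a catalyst.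

Step 7 (alkylidene lactone geometry). The E/Z ratio of phosphono-lactone olefinations with aliphatic aldehydes can be modest, and the enolisable aldehyde may self-condense. The fallback sets out from 8 and comes back at 12. Commercial (S)-5-(hydroxymethyl)oxolan-2-one is protected with 4-methoxybenzyl trichloroacetimidate (cat. camphorsulfonic acid) to give the PMB lactone F4. Its lithium enolate (LDA, THF, −78 °C) adds to 8 to give the aldol adduct F5. MsCl/Et3N converts this into the mesylate F6, which is not isolated; DBU then eliminates it by an E1cB pathway to the thermodynamically favoured (E)-alkylidene lactone 12.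

Step 13 (vinylalumination of a hindered α-silyloxy aldehyde). The alane may reduce the aldehyde or add sluggishly. The fallback sets out from 17 and comes back at 20. The lithium enolate of methyl 3-(phenylselanyl)propanoate (LDA, THF, −78 °C) adds to 17 to give the aldol selenide F7. H2O2/pyridine (CH2Cl2, 0 °C) oxidises it to the selenoxide F8, which is not isolated and undergoes syn-elimination toward the only available β-hydrogen to give the methylidene ester 20.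

**Further compounds**
F1 | step 16 | methyl (2Z,4S,6E,10E)-2-(bromomethyl)-4-(TBSO)-10-(TBSO-methyl)-6-(TBDPSO-methyl)-12-(TESO)dodeca-2,6,10-trienoate | CC[Si](CC)(CC)OC/C=C(/CO[Si](C)(C)C(C)(C)C)CC/C=C(/CO[Si](c1ccccc1)(c1ccccc1)C(C)(C)C)C[C@H](O[Si](C)(C)C(C)(C)C)/C=C(\CBr)C(=O)OC
F2 | step 16 | methyl (2Z,4S,6E,10E)-2-(bromomethyl)-12-hydroxy-4-(TBSO)-10-(TBSO-methyl)-6-(TBDPSO-methyl)dodeca-2,6,10-trienoate | OC/C=C(/CO[Si](C)(C)C(C)(C)C)CC/C=C(/CO[Si](c1ccccc1)(c1ccccc1)C(C)(C)C)C[C@H](O[Si](C)(C)C(C)(C)C)/C=C(\CBr)C(=O)OC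
F3 | step 16 | methyl (2Z,4S,6E,10E)-2-(bromomethyl)-12-oxo-4-(TBSO)-10-(TBSO-methyl)-6-(TBDPSO-methyl)dodeca-2,6,10-trienoate | O=C/C=C(/CO[Si](C)(C)C(C)(C)C)CC/C=C(/CO[Si](c1ccccc1)(c1ccccc1)C(C)(C)C)C[C@H](O[Si](C)(C)C(C)(C)C)/C=C(\CBr)C(=O)OC
F4 | step 7 | (S)-5-(PMBO-methyl)oxolan-2-one | COc1ccc(COC[C@@H]2CCC(=O)O2)cc1
F5 | step 7 | (5S)-3-[(E)-1-hydroxy-4-(TBSO-methyl)-6-(TESO)hex-4-en-1-yl]-5-(PMBO-methyl)oxolan-2-one (diastereomer mixture) | CC[Si](CC)(CC)OC/C=C(/CO[Si](C)(C)C(C)(C)C)CCC(O)C1C[C@@H](COCc2ccc(OC)cc2)OC1=O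
F6 | step 7 | (5S)-3-[(E)-1-(methanesulfonyloxy)-4-(TBSO-methyl)-6-(TESO)hex-4-en-1-yl]-5-(PMBO-methyl)oxolan-2-one (diastereomer mixture) | CC[Si](CC)(CC)OC/C=C(/CO[Si](C)(C)C(C)(C)C)CCC(OS(C)(=O)=O)C1C[C@@H](COCc2ccc(OC)cc2)OC1=O
F7 | step 13 | methyl (4S,6E,10E)-3-hydroxy-2-[(phenylselanyl)methyl]-4-(TBSO)-10-(TBSO-methyl)-6-(TBDPSO-methyl)-12-(TESO)dodeca-6,10-dienoate (diastereomer mixture) | CC[Si](CC)(CC)OC/C=C(/CO[Si](C)(C)C(C)(C)C)CC/C=C(/CO[Si](c1ccccc1)(c1ccccc1)C(C)(C)C)C[C@H](O[Si](C)(C)C(C)(C)C)C(O)C(C[Se]c1ccccc1)C(=O)OC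
F8 | step 13 | methyl (4S,6E,10E)-3-hydroxy-2-[(phenylseleninyl)methyl]-4-(TBSO)-10-(TBSO-methyl)-6-(TBDPSO-methyl)-12-(TESO)dodeca-6,10-dienoate (diastereomer mixture) | CC[Si](CC)(CC)OC/C=C(/CO[Si](C)(C)C(C)(C)C)CC/C=C(/CO[Si](c1ccccc1)(c1ccccc1)C(C)(C)C)C[C@H](O[Si](C)(C)C(C)(C)C)C(O)C(C[Se](=O)c1ccccc1)C(=O)OC
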